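The route rests on disconnecting the aryl ether bond O1–C2 of the dihydrofuran ring. In the last step fluoride unmasks the ring-B phenol of a preformed flavone and the phenoxide opens a neighbouring (1S,2R)-2,3-epoxy alcohol at its secondary carbon (5-exo-tet, inversion), so that one operation forms O1–C2, sets C2, reveals the tertiary alcohol from the epoxide oxygen and frees the 5,7-diol. The step exploits the vicinal O1–C2–C(CH3)2–OH array and the trans C2/C3 relationship of the dihydrofuran ring. The precursor is a tris-silylated threo epoxy alcohol made from a salicylaldehyde by asymmetric isobutenylzinc addition and hydroxyl-directed epoxidation.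

Key step: step 9

Remark: the (2S,3S) descriptors correspond to the 2,3-trans dihydrobenzofuran (3-OH and 2-hydroxypropan-2-yl on opposite faces), which is the isomer made; the Re-face sense of the (2R) ligand in step 8 is assigned by analogy with the Si-face selectivity of its (2S) antipode for aromatic aldehydes.

Step 1
Reactants: 1 4-(prop-2-en-1-yloxy)benzoic acid
Product: 2 4-(prop-2-en-1-yloxy)benzoyl chloride
Conditions: (COCl)2, cat. DMF, CH2Cl2, 0 °C to rt; evaporate, use crude
Reagents that add atoms: oxalyl chloride ClC(=O)C(=O)Cl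
Why: Acyl chloride formation via the Vilsmeier-type chloroiminium catalyst is routine for an aryl carboxylic acid and leaves the allyl ether untouched.

Step 2
Reactants: 3 1-(2,4,6-trihydroxyphenyl)ethan-1-one (dried), 2 4-(prop-2-en-1-yloxy)benzoyl chloride
Product: 5 5,7-dihydroxy-2-[4-(prop-2-en-1-yloxy)phenyl]-4H-chromen-4-one, via β-diketone 4 (not isolated)
Conditions: 3, LiN(SiMe3)2 (4.5 equiv), THF, −78 to −10 °C; 2, −78 °C to rt; aq HCl; then H2SO4 (0.5%) in AcOH, 95 °C
Reagents that add atoms: none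
Why: C-Aroylation of the lithium polyanion of the unprotected acetophenone gives the 1,3-diketone 4 directly (the product of a Baker–Venkataraman rearrangement without the ester stage), and acid cyclodehydration through the 2-hydroxyl group closes ring C, the symmetric ring A allowing only one regiochemical outcome.

Step 3
Reactants: 5 5,7-dihydroxy-2-[4-(prop-2-en-1-yloxy)phenyl]-4H-chromen-4-one
Product: 6 5,7-bis(methoxymethoxy)-2-[4-(prop-2-en-1-yloxy)phenyl]-4H-chromen-4-one
Conditions: NaH (3 equiv), MeOCH2Cl (3 equiv), DMF, 0 °C to rt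
Reagents that add atoms: chloromethyl methyl ether COCCl
Why: Williamson-type alkylation of the sodium phenoxides caps both ring-A hydroxyl groups as acetals, the chelated 5-OH requiring the strong base, so that ring A carries no phenoxide in steps 4 to 6.

Step 4
Reactants: 6 5,7-bis(methoxymethoxy)-2-[4-(prop-2-en-1-yloxy)phenyl]-4H-chromen-4-one
Product: 7 2-[4-hydroxy-3-(prop-2-en-1-yl)phenyl]-5,7-bis(methoxymethoxy)-4H-chromen-4-one
Conditions: PhNEt2, 200 °C, sealed tube
Reagents that add atoms: none
Why: Aromatic Claisen rearrangement ([3,3]-sigmatropic shift, then tautomerisation) transfers the allyl group to an ortho position of ring B (both are equivalent, para is blocked) and at the same time releases the 4'-phenol as the only free hydroxyl group.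

Step 5
Reactants: 7 2-[4-hydroxy-3-(prop-2-en-1-yl)phenyl]-5,7-bis(methoxymethoxy)-4H-chromen-4-one
Product: 8 5-[5,7-bis(methoxymethoxy)-4-oxo-4H-chromen-2-yl]-2-hydroxy-3-(prop-2-en-1-yl)benzaldehyde
Conditions: MgCl2, Et3N, (CH2O)n, MeCN, reflux; aq NH4Cl
Reagents that add atoms: paraformaldehyde (as formaldehyde) C=O
Why: Casnati–Skattebøl ortho-formylation, in which the magnesium phenoxide binds formaldehyde and delivers it to the only free ortho position, the hydroxymethyl intermediate being oxidised by a second formaldehyde, while the acetal-capped ring A cannot form a phenoxide and stays inert.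

Step 6
Reactants: 8 5-[5,7-bis(methoxymethoxy)-4-oxo-4H-chromen-2-yl]-2-hydroxy-3-(prop-2-en-1-yl)benzaldehyde
Product: 9 5-[5,7-bis(methoxymethoxy)-4-oxo-4H-chromen-2-yl]-2-hydroxy-3-(3-methylbut-2-en-1-yl)benzaldehyde
Conditions: second-generation Grubbs catalyst (5 mol%), 2-methylbut-2-ene (excess), CH2Cl2, 40 °C
Reagents that add atoms: 2-methylbut-2-ene CC=C(C)C
Why: Olefin cross-metathesis of the terminal allyl group with excess 2-methylbut-2-ene installs the prenyl terminus (no E/Z issue), the electron-poor trisubstituted chromone olefin, the phenol and the aldehyde being tolerated by the ruthenium carbene.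

Step 7
Reactants: 9 5-[5,7-bis(methoxymethoxy)-4-oxo-4H-chromen-2-yl]-2-hydroxy-3-(3-methylbut-2-en-1-yl)benzaldehyde
Product: 10 3-(3-methylbut-2-en-1-yl)-5-{4-oxo-5,7-bis[(triethylsilyl)oxy]-4H-chromen-2-yl}-2-[(triethylsilyl)oxy]benzaldehyde
Conditions: Et3SiOTf (6 equiv), 2,2'-bipyridyl (9 equiv), CH2Cl2, 0 °C to rt; aq NaHCO3
Reagents that add atoms: triethylsilyl trifluoromethanesulfonate CC[Si](CC)(CC)OS(=O)(=O)C(F)(F)F
Why: Silyl triflate with 2,2'-bipyridyl converts aryl methoxymethyl ethers directly into aryl silyl ethers (the acetal carbon leaves as an N-methoxymethylbipyridinium salt) and silylates the free phenol in the same buffered, non-acidic operation, so that every phenol carries a fluoride-labile group before acid-sensitive functionality is introduced.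

Step 8
Reactants: 10 3-(3-methylbut-2-en-1-yl)-5-{4-oxo-5,7-bis[(triethylsilyl)oxy]-4H-chromen-2-yl}-2-[(triethylsilyl)oxy]benzaldehyde
Product: 12 2-{3-[(S)-hydroxy[(2R)-3,3-dimethyloxiran-2-yl]methyl]-5-(3-methylbut-2-en-1-yl)-4-[(triethylsilyl)oxy]phenyl}-5,7-bis[(triethylsilyl)oxy]-4H-chromen-4-one, via zinc alkoxide 11 (not isolated)
Conditions: (Me2C=CH)2Zn (from Me2C=CHMgBr and ZnCl2, MgBrCl precipitated with 1,4-dioxane), (+)-MIB (10 mol%), toluene, −10 °C; then t-BuOOH (in decane), Ti(OiPr)4 (20 mol%), −20 °C; aq NH4Cl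
Reagents that add atoms: bis(2-methylprop-1-en-1-yl)zinc CC(C)=C[Zn]C=C(C)C; tert-butyl hydroperoxide CC(C)(C)OO
Why: Amino-alcohol-catalysed enantioselective alkenylzinc addition, in which the (2R) enantiomer of 3-exo-morpholinoisoborneol directs the alkenyl group to the Re face to give the (R)-alkoxide 11, is followed in the same flask by epoxidation directed by a tetravalent titanium alkoxide, where allylic 1,3-strain from the Z-methyl group holds the carbinol hydrogen in the olefin plane and oxygen is delivered syn to the alkoxide, giving the threo (1S,2R) epoxy alcohol and leaving the undirected prenyl olefin untouched.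

Step 9
Reactants: 12 2-{3-[(S)-hydroxy[(2R)-3,3-dimethyloxiran-2-yl]methyl]-5-(3-methylbut-2-en-1-yl)-4-[(triethylsilyl)oxy]phenyl}-5,7-bis[(triethylsilyl)oxy]-4H-chromen-4-one
Product: 14 5,7-dihydroxy-2-[(2S,3S)-3-hydroxy-2-(2-hydroxypropan-2-yl)-7-(3-methylbut-2-en-1-yl)-2,3-dihydro-1-benzofuran-5-yl]-4H-chromen-4-one, via phenoxide 13 (not isolated)
Conditions: Bu4NF (4 equiv), THF, 0 °C to rt; aq NH4Cl
Reagents that add atoms: none
Why: Fluoride cleaves the three aryl O–Si bonds and the ring-B phenoxide 13 attacks the secondary epoxide carbon from the side opposite its C–O bond in an intramolecular SN2 reaction, the epoxide oxygen becoming the tertiary side-chain alkoxide. The closest known reaction type is the base-mediated cyclisation of ortho-(2,3-epoxy-3-methylbutyl)phenols to 2-(2-hydroxypropan-2-yl)-2,3-dihydrobenzofurans, here run as a desilylative cascade. The dihydrofuran ring closes in the 5-exo-tet mode. C2 is fixed by stereospecific inversion of the (2R) epoxide carbon to (2S), while the (S) carbinol carbon C3 is carried through untouched, so the threo epoxy alcohol maps onto the trans 2,3-product. The step needs 5-exo attack at the secondary carbon, not 6-endo attack at the tertiary carbon (which would give a chromane-3,4-diol) and not Payne migration. Basic, Lewis-acid-free conditions disfavour substitution at the tertiary centre, the collinear trajectory is available only in the five-membered transition state, and the phenol, far more acidic than the secondary alcohol, is the only oxygen nucleophile ionised to a useful extent.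

Compound list
1 | 4-(prop-2-en-1-yloxy)benzoic acid | C=CCOc1ccc(C(=O)O)cc1 | starting material
2 | 4-(prop-2-en-1-yloxy)benzoyl chloride | C=CCOc1ccc(C(=O)Cl)cc1 | intermediate
3 | 1-(2,4,6-trihydroxyphenyl)ethan-1-one | CC(=O)c1c(O)cc(O)cc1O | starting material
4 | 1-[4-(prop-2-en-1-yloxy)phenyl]-3-(2,4,6-trihydroxyphenyl)propane-1,3-dione (not isolated) | C=CCOc1ccc(C(=O)CC(=O)c2c(O)cc(O)cc2O)cc1 | intermediate
5 | 5,7-dihydroxy-2-[4-(prop-2-en-1-yloxy)phenyl]-4H-chromen-4-one | C=CCOc1ccc(-c2cc(=O)c3c(O)cc(O)cc3o2)cc1 | intermediate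
6 | 5,7-bis(methoxymethoxy)-2-[4-(prop-2-en-1-yloxy)phenyl]-4H-chromen-4-one | C=CCOc1ccc(-c2cc(=O)c3c(OCOC)cc(OCOC)cc3o2)cc1 | intermediate
7 | 2-[4-hydroxy-3-(prop-2-en-1-yl)phenyl]-5,7-bis(methoxymethoxy)-4H-chromen-4-one | C=CCc1cc(-c2cc(=O)c3c(OCOC)cc(OCOC)cc3o2)ccc1O | intermediate
8 | 5-[5,7-bis(methoxymethoxy)-4-oxo-4H-chromen-2-yl]-2-hydroxy-3-(prop-2-en-1-yl)benzaldehyde | C=CCc1cc(-c2cc(=O)c3c(OCOC)cc(OCOC)cc3o2)cc(C=O)c1O | intermediate
9 | 5-[5,7-bis(methoxymethoxy)-4-oxo-4H-chromen-2-yl]-2-hydroxy-3-(3-methylbut-2-en-1-yl)benzaldehyde | CC(C)=CCc1cc(-c2cc(=O)c3c(OCOC)cc(OCOC)cc3o2)cc(C=O)c1O | intermediate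
10 | 3-(3-methylbut-2-en-1-yl)-5-{4-oxo-5,7-bis[(triethylsilyl)oxy]-4H-chromen-2-yl}-2-[(triethylsilyl)oxy]benzaldehyde | CC(C)=CCc1cc(-c2cc(=O)c3c(O[Si](CC)(CC)CC)cc(O[Si](CC)(CC)CC)cc3o2)cc(C=O)c1O[Si](CC)(CC)CC | intermediate
11 | (2-methylprop-1-en-1-yl)zinc (R)-alkoxide of the allylic alcohol from 10 (not isolated) | CC(C)=CCc1cc(-c2cc(=O)c3c(O[Si](CC)(CC)CC)cc(O[Si](CC)(CC)CC)cc3o2)cc([C@H](O[Zn]C=C(C)C)C=C(C)C)c1O[Si](CC)(CC)CC | intermediate
12 | 2-{3-[(S)-hydroxy[(2R)-3,3-dimethyloxiran-2-yl]methyl]-5-(3-methylbut-2-en-1-yl)-4-[(triethylsilyl)oxy]phenyl}-5,7-bis[(triethylsilyl)oxy]-4H-chromen-4-one | CC(C)=CCc1cc(-c2cc(=O)c3c(O[Si](CC)(CC)CC)cc(O[Si](CC)(CC)CC)cc3o2)cc([C@H](O)[C@H]4OC4(C)C)c1O[Si](CC)(CC)CC | intermediate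
13 | tetrabutylammonium phenoxide of the desilylated epoxy alcohol, drawn as the ring-B mono-phenoxide (not isolated) | CC(C)=CCc1cc(-c2cc(=O)c3c(O)cc(O)cc3o2)cc([C@H](O)[C@H]4OC4(C)C)c1[O-].CCCC[N+](CCCC)(CCCC)CCCC | intermediate
14 | 5,7-dihydroxy-2-[(2S,3S)-3-hydroxy-2-(2-hydroxypropan-2-yl)-7-(3-methylbut-2-en-1-yl)-2,3-dihydro-1-benzofuran-5-yl]-4H-chromen-4-one | CC(C)=CCc1cc(-c2cc(=O)c3c(O)cc(O)cc3o2)cc2c1O[C@H](C(C)(C)O)[C@H]2O | target

Total step count: 9. Longest linear sequence: 9 steps (1 to 14; compound 3 enters at step 2).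

Steps most likely to fail

Step 8. The enantioselectivity may be eroded by an uncatalysed, salt-promoted background addition of the Grignard-derived zinc reagent. The triethylsilyl group may migrate from the phenol oxygen to the neighbouring zinc alkoxide, which removes the directing group for the epoxidation. Fallback, from 10 back to 12: a catalytic asymmetric Nozaki–Hiyama–Kishi reaction of 10 with 1-bromo-2-methylprop-1-ene (CrCl2 10 mol%, NiCl2 2 mol%, Mn powder, Cp2ZrCl2, chiral oxazoline–sulfonamide ligand, MeCN) should give the free allylic alcohol 2-{3-[(1R)-1-hydroxy-3-methylbut-2-en-1-yl]-5-(3-methylbut-2-en-1-yl)-4-[(triethylsilyl)oxy]phenyl}-5,7-bis[(triethylsilyl)oxy]-4H-chromen-4-one F1. This is isolated on base-washed silica and epoxidised separately with Ti(OiPr)4 and t-BuOOH in CH2Cl2 at −20 °C under the same allylic 1,3-strain control, rejoining the route at 12.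

Step 7. Exchange at the hindered, chelated 5-position may stay incomplete, and the labile 5-O and 4'-O triethylsilyl groups may be lost during work-up and chromatography. Fallback, from 9 back to 10: acid methanolysis of both acetals (HCl in MeOH, 40 °C) should give the triphenol 2-hydroxy-5-(5,7-dihydroxy-4-oxo-4H-chromen-2-yl)-3-(3-methylbut-2-en-1-yl)benzaldehyde F2. Persilylation with Et3SiCl and imidazole in DMF then returns to 10.

Step 5. Formylation of the electron-poor, hydrogen-bonded phenoxide may be sluggish, and prolonged heating may divert material into methoxymethylated by-products. Fallback, from 7 back to 8: condensation of 7 with phenylboronic acid and paraformaldehyde (cat. propionic acid, toluene, reflux with water removal) should give the cyclic boronate 5,7-bis(methoxymethoxy)-2-[2-phenyl-8-(prop-2-en-1-yl)-4H-1,3,2-benzodioxaborinin-6-yl]-4H-chromen-4-one F3. Transesterification with propane-1,3-diol releases the salicyl alcohol 2-[4-hydroxy-3-(hydroxymethyl)-5-(prop-2-en-1-yl)phenyl]-5,7-bis(methoxymethoxy)-4H-chromen-4-one F4, and MnO2 in CH2Cl2 oxidises the benzylic alcohol to rejoin the route at 8.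

Further compounds
F1 | step 8 | 2-{3-[(1R)-1-hydroxy-3-methylbut-2-en-1-yl]-5-(3-methylbut-2-en-1-yl)-4-[(triethylsilyl)oxy]phenyl}-5,7-bis[(triethylsilyl)oxy]-4H-chromen-4-one | CC(C)=CCc1cc(-c2cc(=O)c3c(O[Si](CC)(CC)CC)cc(O[Si](CC)(CC)CC)cc3o2)cc([C@H](O)C=C(C)C)c1O[Si](CC)(CC)CC
F2 | step 7 | 2-hydroxy-5-(5,7-dihydroxy-4-oxo-4H-chromen-2-yl)-3-(3-methylbut-2-en-1-yl)benzaldehyde | CC(C)=CCc1cc(-c2cc(=O)c3c(O)cc(O)cc3o2)cc(C=O)c1O
F3 | step 5 | 5,7-bis(methoxymethoxy)-2-[2-phenyl-8-(prop-2-en-1-yl)-4H-1,3,2-benzodioxaborinin-6-yl]-4H-chromen-4-one | C=CCc1cc(-c2cc(=O)c3c(OCOC)cc(OCOC)cc3o2)cc2COB(c3ccccc3)Oc12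
F4 | step 5 | 2-[4-hydroxy-3-(hydroxymethyl)-5-(prop-2-en-1-yl)phenyl]-5,7-bis(methoxymethoxy)-4H-chromen-4-one | C=CCc1cc(-c2cc(=O)c3c(OCOC)cc(OCOC)cc3o2)cc(CO)c1O
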